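The route rests on the C6–C7 bond (germacrane numbering: C6 is the lactone O–CH, C7 the ring-fusion CH bearing C11), which is shared by the ten-membered carbocycle and the cis-fused γ-lactone. An acyclic chain with a C6 enal at one end and a (Z)-2-(bromomethyl)enoate (C7=C11, C13–Br, C12 ester) at the other is closed by a chromium-mediated intramolecular 2-(alkoxycarbonyl)allylation. γ-Attack forms C6–C7, sets both stereocentres under control of the C9 silyl ether and moves the alkene to the exocyclic C11=C13 position; the alkoxide then lactonizes onto C12. The step exploits the homoallylic array O–C6–C7–C11(=C13)–C12 of the α-methylene lactone. The chain is assembled by a Z-selective Wittig union of two fragments.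

Key step: step 13

Remark: atom labels follow germacrane numbering (C1=C10 and C4=C5 ring alkenes, C9 acetoxy carbon, C14 methyl, C15 acyloxymethyl carbon); TBS = tert-butyldimethylsilyl; lactol 11 is used as its anomer mixture in equilibrium with the open hydroxy ketone.

Step 1
Reactants: 1 tert-butyldimethyl(prop-2-yn-1-yloxy)silane
Product: 3 methyl 4-(TBS-oxy)but-2-ynoate, via lithium acetylide 2 (not isolated)
Conditions: n-BuLi, THF, −78 °C; then ClCO2Me, −78 → 0 °C
Reagents that add atoms: methyl chloroformate, COC(=O)Cl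
Why: Deprotonation of the terminal alkyne and C-acylation of the lithium acetylide with a chloroformate is a standard ynoate synthesis and brings in C6 as the ester carbon.

Step 2
Reactants: 3 methyl 4-(TBS-oxy)but-2-ynoate; 4 3-chloropropan-1-ol
Product: 6 methyl (2Z)-6-hydroxy-3-[(TBS-oxy)methyl]hex-2-enoate, via magnesium alkoxide Grignard reagent 5 (not isolated)
Conditions: 4, i-PrMgCl, THF, −20 °C; Mg, reflux; then CuI·2LiCl (10 mol %), 3, THF, −78 °C; MeOH then aq. NH4Cl at −78 °C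
Reagents that add atoms: none
Why: Copper-catalysed syn-carbometalation (conjugate addition) of the Grignard reagent to the 4-silyloxy ynoate, followed by cold protonation, puts the new C3 chain trans and the CH2OTBS group (C15) cis to the ester, which fixes the C4=C5 geometry.

Step 3
Reactants: 6 methyl (2Z)-6-hydroxy-3-[(TBS-oxy)methyl]hex-2-enoate
Product: 7 methyl (2Z)-6-iodo-3-[(TBS-oxy)methyl]hex-2-enoate
Conditions: PPh3, imidazole, I2, CH2Cl2, 0 °C
Reagents that add atoms: iodine, II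
Why: Appel-type iodination converts the primary alcohol into the iodide under neutral conditions that leave the allylic silyl ether and the enoate untouched.

Step 4
Reactants: 7 methyl (2Z)-6-iodo-3-[(TBS-oxy)methyl]hex-2-enoate
Product: 8 [(4Z)-6-methoxy-6-oxo-4-[(TBS-oxy)methyl]hex-4-en-1-yl]triphenylphosphonium iodide
Conditions: PPh3, MeCN, 80 °C
Reagents that add atoms: triphenylphosphine, c1ccc(cc1)P(c1ccccc1)c1ccccc1
Why: SN2 quaternization of triphenylphosphine by the primary iodide gives the Wittig salt without touching any stereo element.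

Step 5
Reactants: 9 (3S)-3-hydroxyoxolan-2-one
Product: 10 (3S)-3-(TBS-oxy)oxolan-2-one
Conditions: TBSCl, imidazole, DMF, 0 °C → rt
Reagents that add atoms: tert-butyldimethylsilyl chloride, CC(C)(C)[Si](C)(C)Cl
Why: Standard silylation of the secondary alcohol; the future C9 stereocentre comes from the chiral pool and is not touched.

Step 6
Reactants: 10 (3S)-3-(TBS-oxy)oxolan-2-one
Product: 11 (3S)-2-methyl-3-(TBS-oxy)oxolan-2-ol
Conditions: MeLi (1.05 equiv), THF, −78 °C; aq. NH4Cl at −78 °C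
Reagents that add atoms: methyllithium, [Li]C
Why: At −78 °C the lactone takes up one equivalent of methyllithium and the tetrahedral lithium alkoxide survives until the quench, giving the methyl ketone (C10 and C14) masked as its lactol; the new anomeric centre is irrelevant and the α-silyloxy centre is not enolized at this temperature.

Step 7
Reactants: 11 (3S)-2-methyl-3-(TBS-oxy)oxolan-2-ol
Product: 12 (3S)-4-oxo-3-(TBS-oxy)pentyl 2,2-dimethylpropanoate
Conditions: pivaloyl chloride, pyridine, DMAP (cat.), CH2Cl2, 0 °C → rt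
Reagents that add atoms: pivaloyl chloride, CC(C)(C)C(Cl)=O
Why: The lactol equilibrates with the open γ-hydroxy ketone, whose primary alcohol is the only hydroxyl that can be acylated, so pivaloylation drains the mixture to the open-chain α-silyloxy methyl ketone.

Step 8
Reactants: 8 [(4Z)-6-methoxy-6-oxo-4-[(TBS-oxy)methyl]hex-4-en-1-yl]triphenylphosphonium iodide; 12 (3S)-4-oxo-3-(TBS-oxy)pentyl 2,2-dimethylpropanoate
Product: 14 methyl (2Z,6Z,8S)-7-methyl-10-(pivaloyloxy)-8-(TBS-oxy)-3-[(TBS-oxy)methyl]deca-2,6-dienoate, via phosphorus ylide 13 (not isolated)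
Conditions: 8, NaN(SiMe3)2, THF, −78 °C; then 12, −78 °C → rt
Reagents that add atoms: none
Why: Wittig olefination of an α-alkoxy methyl ketone with a salt-free non-stabilized ylide is Z-selective, the oxygen-bearing carbon C9 ending up cis to the ylide chain (C2), which sets the C1=C10 geometry and joins the two fragments; the ketone reacts faster than the pivalate or the hindered enoate.

Step 9
Reactants: 14 methyl (2Z,6Z,8S)-7-methyl-10-(pivaloyloxy)-8-(TBS-oxy)-3-[(TBS-oxy)methyl]deca-2,6-dienoate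
Product: 15 (2Z,6Z,8S)-7-methyl-8-(TBS-oxy)-3-[(TBS-oxy)methyl]deca-2,6-diene-1,10-diol
Conditions: i-Bu2AlH (6 equiv), CH2Cl2, −78 → 0 °C; aq. potassium sodium tartrate
Reagents that add atoms: none
Why: Excess i-Bu2AlH reduces the conjugated methyl ester 1,2 to the allylic alcohol (C6) and cleaves the pivalate (C7) in the same operation, while silyl ethers and alkenes are inert.

Step 10
Reactants: 15 (2Z,6Z,8S)-7-methyl-8-(TBS-oxy)-3-[(TBS-oxy)methyl]deca-2,6-diene-1,10-diol
Product: 16 (2Z,6Z,8S)-7-methyl-8-(TBS-oxy)-3-[(TBS-oxy)methyl]deca-2,6-dienedial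
Conditions: Dess–Martin periodinane, CH2Cl2, 0 °C → rt
Reagents that add atoms: none
Why: Dess–Martin oxidation converts both primary alcohols into aldehydes under near-neutral conditions that should neither isomerize the C4=C5 enal nor eliminate the β-silyloxy group.

Step 11
Reactants: 16 (2Z,6Z,8S)-7-methyl-8-(TBS-oxy)-3-[(TBS-oxy)methyl]deca-2,6-dienedial
Product: 17 methyl (5S,6Z,10Z)-3-hydroxy-6-methyl-2-methylidene-12-oxo-5-(TBS-oxy)-10-[(TBS-oxy)methyl]dodeca-6,10-dienoate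
Conditions: methyl acrylate (excess), DABCO (1 equiv), MeOH (2 equiv), rt
Reagents that add atoms: methyl acrylate, C=CC(=O)OC
Why: The Morita–Baylis–Hillman reaction should take place only at the aliphatic aldehyde C7, because the β,β-disubstituted enal C6 is a much poorer electrophile; the new carbinol centre forms as a mixture that step 12 erases.

Step 12
Reactants: 17 methyl (5S,6Z,10Z)-3-hydroxy-6-methyl-2-methylidene-12-oxo-5-(TBS-oxy)-10-[(TBS-oxy)methyl]dodeca-6,10-dienoate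
Product: 18 methyl (2Z,5S,6Z,10Z)-2-(bromomethyl)-6-methyl-12-oxo-5-(TBS-oxy)-10-[(TBS-oxy)methyl]dodeca-2,6,10-trienoate
Conditions: NBS, Me2S, CH2Cl2, 0 °C; then 17, 0 °C → rt
Reagents that add atoms: N-bromosuccinimide, O=C1CCC(=O)N1Br
Why: The Corey–Kim reagent activates the allylic alcohol and bromide enters by SN2′ with allyl transposition to give the thermodynamically preferred (Z)-2-(bromomethyl)alk-2-enoate; the enal and the silyl ethers are not touched.

Step 13
Reactants: 18 methyl (2Z,5S,6Z,10Z)-2-(bromomethyl)-6-methyl-12-oxo-5-(TBS-oxy)-10-[(TBS-oxy)methyl]dodeca-2,6,10-trienoate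
Product: 21 (3aR,5S,6Z,10Z,11aR)-6-methyl-3-methylidene-5-(TBS-oxy)-10-[(TBS-oxy)methyl]-3a,4,5,8,9,11a-hexahydrocyclodeca[b]furan-2(3H)-one, via allylchromium dichloride 19 (not isolated), via chromium alkoxide of the hydroxy ester 20 (not isolated)
Conditions: CrCl2 (8 equiv), THF, 25 °C, slow addition of 18 to 0.003 M; aq. NH4Cl work-up
Reagents that add atoms: none
Why: Two equivalents of divalent chromium reduce the allylic bromide to the allylchromium species 19 (trivalent chromium), whose γ-carbon C7 adds to the chromium-bound aldehyde C6 through a closed six-membered Zimmerman–Traxler transition state (SE2′, so that C11=C13 becomes the exocyclic methylene), and the chromium alkoxide 20 then acylates itself on the C12 methyl ester in the flask or on work-up. The closest known reaction type is the intramolecular Nozaki–Hiyama–Kishi 2-(alkoxycarbonyl)allylation of an aldehyde by a 2-(bromomethyl)alk-2-enoate, which is known for ten-membered carbocycles of this class. The carbocycle closes by a 10-exo-trig addition to C6=O and the lactone by a 5-exo-trig acyl substitution at C12. The C6/C7 relationship (syn adduct, hence cis-fused lactone) should follow from the allylchromium geometry, with C8 cis to CH2Cr and therefore axial in the chair while the alkenyl residue on C6 is equatorial; the absolute sense (6R,7R) is to be relayed from C9, whose OTBS group is held on the outer face of the forming ring because C9–H lies in the plane of the C1=C10 Z-alkene to avoid A(1,3) strain with C2, and this relay is the least secure element. The step needs γ- over α-attack and 1,2- over 1,4-addition, both secured by the cyclic transition state, and ring closure over oligomerization, secured by high dilution.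

Step 14
Reactants: 21 (3aR,5S,6Z,10Z,11aR)-6-methyl-3-methylidene-5-(TBS-oxy)-10-[(TBS-oxy)methyl]-3a,4,5,8,9,11a-hexahydrocyclodeca[b]furan-2(3H)-one
Product: 22 (3aR,5S,6Z,10Z,11aR)-5-hydroxy-10-(hydroxymethyl)-6-methyl-3-methylidene-3a,4,5,8,9,11a-hexahydrocyclodeca[b]furan-2(3H)-one
Conditions: HF·pyridine, pyridine/THF, 0 °C → rt
Reagents that add atoms: none
Why: Buffered HF cleaves both silyl ethers under mildly acidic conditions, which the α-methylene lactone tolerates better than basic fluoride sources.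

Step 15
Reactants: 22 (3aR,5S,6Z,10Z,11aR)-5-hydroxy-10-(hydroxymethyl)-6-methyl-3-methylidene-3a,4,5,8,9,11a-hexahydrocyclodeca[b]furan-2(3H)-one
Product: 23 [(3aR,5S,6Z,10Z,11aR)-5-hydroxy-6-methyl-3-methylidene-2-oxo-2,3,3a,4,5,8,9,11a-octahydrocyclodeca[b]furan-10-yl]methyl 3-methylbutanoate
Conditions: 3-methylbutanoyl chloride (1.05 equiv), 2,4,6-collidine, CH2Cl2, −78 → −40 °C
Reagents that add atoms: 3-methylbutanoyl chloride, CC(C)CC(Cl)=O
Why: Acylation at low temperature with a hindered base should discriminate the primary allylic alcohol (C15) from the secondary alcohol at C9, which is flanked by the trisubstituted alkene.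

Step 16
Reactants: 23 [(3aR,5S,6Z,10Z,11aR)-5-hydroxy-6-methyl-3-methylidene-2-oxo-2,3,3a,4,5,8,9,11a-octahydrocyclodeca[b]furan-10-yl]methyl 3-methylbutanoate
Product: 24 [(3aR,5S,6Z,10Z,11aR)-5-(acetyloxy)-6-methyl-3-methylidene-2-oxo-2,3,3a,4,5,8,9,11a-octahydrocyclodeca[b]furan-10-yl]methyl 3-methylbutanoate
Conditions: Ac2O, pyridine, DMAP (cat.), CH2Cl2, 0 °C
Reagents that add atoms: acetic anhydride, CC(=O)OC(C)=O
Why: Standard acetylation of the remaining secondary alcohol with retention at C9 completes the target.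

Compound list
1 | tert-butyldimethyl(prop-2-yn-1-yloxy)silane | C#CCO[Si](C)(C)C(C)(C)C | starting material
2 | lithium acetylide of 1 | [Li]C#CCO[Si](C)(C)C(C)(C)C | intermediate (not isolated)
3 | methyl 4-(TBS-oxy)but-2-ynoate | COC(=O)C#CCO[Si](C)(C)C(C)(C)C | intermediate
4 | 3-chloropropan-1-ol | OCCCCl | starting material
5 | chloromagnesium 3-(chloromagnesio)propan-1-olate | Cl[Mg]OCCC[Mg]Cl | intermediate (not isolated)
6 | methyl (2Z)-6-hydroxy-3-[(TBS-oxy)methyl]hex-2-enoate | COC(=O)/C=C(\CO[Si](C)(C)C(C)(C)C)CCCO | intermediate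
7 | methyl (2Z)-6-iodo-3-[(TBS-oxy)methyl]hex-2-enoate | COC(=O)/C=C(\CO[Si](C)(C)C(C)(C)C)CCCI | intermediate
8 | [(4Z)-6-methoxy-6-oxo-4-[(TBS-oxy)methyl]hex-4-en-1-yl]triphenylphosphonium iodide | COC(=O)/C=C(\CO[Si](C)(C)C(C)(C)C)CCC[P+](c1ccccc1)(c1ccccc1)c1ccccc1.[I-] | intermediate
9 | (3S)-3-hydroxyoxolan-2-one | O[C@H]1CCOC1=O | starting material
10 | (3S)-3-(TBS-oxy)oxolan-2-one | CC(C)(C)[Si](C)(C)O[C@H]1CCOC1=O | intermediate
11 | (3S)-2-methyl-3-(TBS-oxy)oxolan-2-ol (anomer mixture) | CC(C)(C)[Si](C)(C)O[C@H]1CCOC1(C)O | intermediate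
12 | (3S)-4-oxo-3-(TBS-oxy)pentyl 2,2-dimethylpropanoate | CC(=O)[C@H](CCOC(=O)C(C)(C)C)O[Si](C)(C)C(C)(C)C | intermediate
13 | phosphorus ylide of 8 | COC(=O)/C=C(\CO[Si](C)(C)C(C)(C)C)CCC=P(c1ccccc1)(c1ccccc1)c1ccccc1 | intermediate (not isolated)
14 | methyl (2Z,6Z,8S)-7-methyl-10-(pivaloyloxy)-8-(TBS-oxy)-3-[(TBS-oxy)methyl]deca-2,6-dienoate | COC(=O)/C=C(\CO[Si](C)(C)C(C)(C)C)CC/C=C(/C)[C@H](CCOC(=O)C(C)(C)C)O[Si](C)(C)C(C)(C)C | intermediate
15 | (2Z,6Z,8S)-7-methyl-8-(TBS-oxy)-3-[(TBS-oxy)methyl]deca-2,6-diene-1,10-diol | OC/C=C(\CO[Si](C)(C)C(C)(C)C)CC/C=C(/C)[C@H](CCO)O[Si](C)(C)C(C)(C)C | intermediate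
16 | (2Z,6Z,8S)-7-methyl-8-(TBS-oxy)-3-[(TBS-oxy)methyl]deca-2,6-dienedial | O=C/C=C(\CO[Si](C)(C)C(C)(C)C)CC/C=C(/C)[C@H](CC=O)O[Si](C)(C)C(C)(C)C | intermediate
17 | methyl (5S,6Z,10Z)-3-hydroxy-6-methyl-2-methylidene-12-oxo-5-(TBS-oxy)-10-[(TBS-oxy)methyl]dodeca-6,10-dienoate (C3 epimer mixture) | O=C/C=C(\CO[Si](C)(C)C(C)(C)C)CC/C=C(/C)[C@H](CC(O)C(=C)C(=O)OC)O[Si](C)(C)C(C)(C)C | intermediate
18 | methyl (2Z,5S,6Z,10Z)-2-(bromomethyl)-6-methyl-12-oxo-5-(TBS-oxy)-10-[(TBS-oxy)methyl]dodeca-2,6,10-trienoate | O=C/C=C(\CO[Si](C)(C)C(C)(C)C)CC/C=C(/C)[C@H](C/C=C(\CBr)C(=O)OC)O[Si](C)(C)C(C)(C)C | intermediate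
19 | allylchromium dichloride from 18 (trivalent chromium, THF-solvated) | O=C/C=C(\CO[Si](C)(C)C(C)(C)C)CC/C=C(/C)[C@H](C/C=C(\C[Cr](Cl)Cl)C(=O)OC)O[Si](C)(C)C(C)(C)C | intermediate (not isolated)
20 | methyl 2-[(1R,2R,3Z,7Z,9S)-2-hydroxy-8-methyl-9-(TBS-oxy)-4-[(TBS-oxy)methyl]cyclodeca-3,7-dien-1-yl]prop-2-enoate (present as its chromium alkoxide) | O[C@@H]1/C=C(\CO[Si](C)(C)C(C)(C)C)CC/C=C(/C)[C@@H](O[Si](C)(C)C(C)(C)C)C[C@@H]1C(=C)C(=O)OC | intermediate (not isolated)
21 | (3aR,5S,6Z,10Z,11aR)-6-methyl-3-methylidene-5-(TBS-oxy)-10-[(TBS-oxy)methyl]-3a,4,5,8,9,11a-hexahydrocyclodeca[b]furan-2(3H)-one | C=C1C(=O)O[C@@H]2/C=C(\CO[Si](C)(C)C(C)(C)C)CC/C=C(/C)[C@@H](O[Si](C)(C)C(C)(C)C)C[C@H]12 | intermediate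
22 | (3aR,5S,6Z,10Z,11aR)-5-hydroxy-10-(hydroxymethyl)-6-methyl-3-methylidene-3a,4,5,8,9,11a-hexahydrocyclodeca[b]furan-2(3H)-one | C=C1C(=O)O[C@@H]2/C=C(\CO)CC/C=C(/C)[C@@H](O)C[C@H]12 | intermediate
23 | [(3aR,5S,6Z,10Z,11aR)-5-hydroxy-6-methyl-3-methylidene-2-oxo-2,3,3a,4,5,8,9,11a-octahydrocyclodeca[b]furan-10-yl]methyl 3-methylbutanoate | C=C1C(=O)O[C@@H]2/C=C(\COC(=O)CC(C)C)CC/C=C(/C)[C@@H](O)C[C@H]12 | intermediate
24 | [(3aR,5S,6Z,10Z,11aR)-5-(acetyloxy)-6-methyl-3-methylidene-2-oxo-2,3,3a,4,5,8,9,11a-octahydrocyclodeca[b]furan-10-yl]methyl 3-methylbutanoate | C=C1C(=O)O[C@@H]2/C=C(\COC(=O)CC(C)C)CC/C=C(/C)[C@@H](OC(C)=O)C[C@H]12 | target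

Total step count: 16
Longest linear sequence: 13 steps (steps 1–4 and 8–16)

Steps most likely to fail

Step 13. The relay from C9 may be mismatched: the aldehyde is then delivered to the other face of the allylchromium and the cis-lactone forms with the opposite (3aS,11aS) ring fusion next to the (5S) silyl ether, or as a mixture. The fallback runs the same closure in the C9-epimeric series and corrects C9 afterwards by Mitsunobu inversion; it sets out from phosphonium salt 8 and comes back to the route at target 24. Commercial (3R)-3-hydroxyoxolan-2-one (O[C@@H]1CCOC1=O) is silylated to (3R)-3-(TBS-oxy)oxolan-2-one F1, opened with MeLi to lactol F2 and pivaloylated to the (3R)-ketone F3 under the conditions of steps 5–7. Wittig union of F3 with ylide 13 gives the (8R)-dienoate F4, i-Bu2AlH the (8R)-diol F5, Dess–Martin oxidation the (8R)-dialdehyde F6, the Morita–Baylis–Hillman reaction the adduct F7 and NBS/Me2S the (5R)-bromide F8. Closure of F8 with CrCl2 should then give the (3aR,5R,11aR)-bis-silyl lactone F9, HF·pyridine the (5R)-diol F10 and 3-methylbutanoyl chloride the (5R)-hydroxy ester F11. Mitsunobu reaction of F11 (AcOH, PPh3, DIAD, toluene, 0 °C) installs the acetate with inversion at C9 and gives 24.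

Step 11. Under the amine catalyst the β-silyloxy aldehyde may lose silanol, the enal may be attacked or isomerized, or the conversion may stall. The fallback masks C6 and builds the acrylate without an amine; it sets out from diol 15 and comes back to the route at bromide 18. MnO2 in CH2Cl2 oxidizes only the allylic alcohol to the hydroxy enal F12, and HC(OMe)3 with CeCl3·7H2O in MeOH gives the hydroxy dimethyl acetal F13. Dess–Martin oxidation gives the acetal aldehyde F14. Vinylalumination (the α-(methoxycarbonyl)vinyl alane from methyl propiolate, i-Bu2AlH and N-methylmorpholine N-oxide, THF, 0 °C) gives the acetal allylic alcohol F15, and NBS/Me2S the acetal bromide F16. Hydrolysis of the acetal of F16 with oxalic acid on wet silica gel gives 18.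

Step 8. The Z selectivity may erode, the basic ylide may enolize and epimerize ketone 12, or proton transfer may occur within the ester-bearing ylide. The fallback builds the Z-trisubstituted alkene by stereospecific vinyl iodide chemistry; it sets out from alcohol 6 and comes back to the route at dienoate 14. Dess–Martin oxidation of 6 gives the aldehyde F17, and Stork–Zhao olefination (EtPPh3I, n-BuLi, I2, then NaN(SiMe3)2, THF, −78 °C) gives the (Z)-vinyl iodide F18. Propane-1,3-diol is monoacylated with pivaloyl chloride to 3-hydroxypropyl pivalate F19 and oxidized (Swern) to 3-oxopropyl pivalate F20. Asymmetric Nozaki–Hiyama–Kishi coupling of F18 with F20 (CrCl2, NiCl2 cat., chiral sulfonamide ligand, THF) should give the (8S)-allylic alcohol F21 with retention of the alkene geometry. Silylation of F21 (TBSOTf, 2,6-lutidine) gives 14.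

Further compounds
F1 | step 13 | (3R)-3-(TBS-oxy)oxolan-2-one | CC(C)(C)[Si](C)(C)O[C@@H]1CCOC1=O
F2 | step 13 | (3R)-2-methyl-3-(TBS-oxy)oxolan-2-ol (anomer mixture) | CC(C)(C)[Si](C)(C)O[C@@H]1CCOC1(C)O
F3 | step 13 | (3R)-4-oxo-3-(TBS-oxy)pentyl 2,2-dimethylpropanoate | CC(=O)[C@@H](CCOC(=O)C(C)(C)C)O[Si](C)(C)C(C)(C)C
F4 | step 13 | methyl (2Z,6Z,8R)-7-methyl-10-(pivaloyloxy)-8-(TBS-oxy)-3-[(TBS-oxy)methyl]deca-2,6-dienoate | COC(=O)/C=C(\CO[Si](C)(C)C(C)(C)C)CC/C=C(/C)[C@@H](CCOC(=O)C(C)(C)C)O[Si](C)(C)C(C)(C)C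
F5 | step 13 | (2Z,6Z,8R)-7-methyl-8-(TBS-oxy)-3-[(TBS-oxy)methyl]deca-2,6-diene-1,10-diol | OC/C=C(\CO[Si](C)(C)C(C)(C)C)CC/C=C(/C)[C@@H](CCO)O[Si](C)(C)C(C)(C)C
F6 | step 13 | (2Z,6Z,8R)-7-methyl-8-(TBS-oxy)-3-[(TBS-oxy)methyl]deca-2,6-dienedial | O=C/C=C(\CO[Si](C)(C)C(C)(C)C)CC/C=C(/C)[C@@H](CC=O)O[Si](C)(C)C(C)(C)C
F7 | step 13 | methyl (5R,6Z,10Z)-3-hydroxy-6-methyl-2-methylidene-12-oxo-5-(TBS-oxy)-10-[(TBS-oxy)methyl]dodeca-6,10-dienoate | O=C/C=C(\CO[Si](C)(C)C(C)(C)C)CC/C=C(/C)[C@@H](CC(O)C(=C)C(=O)OC)O[Si](C)(C)C(C)(C)C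
F8 | step 13 | methyl (2Z,5R,6Z,10Z)-2-(bromomethyl)-6-methyl-12-oxo-5-(TBS-oxy)-10-[(TBS-oxy)methyl]dodeca-2,6,10-trienoate | O=C/C=C(\CO[Si](C)(C)C(C)(C)C)CC/C=C(/C)[C@@H](C/C=C(\CBr)C(=O)OC)O[Si](C)(C)C(C)(C)C
F9 | step 13 | (3aR,5R,6Z,10Z,11aR)-6-methyl-3-methylidene-5-(TBS-oxy)-10-[(TBS-oxy)methyl]-3a,4,5,8,9,11a-hexahydrocyclodeca[b]furan-2(3H)-one | C=C1C(=O)O[C@@H]2/C=C(\CO[Si](C)(C)C(C)(C)C)CC/C=C(/C)[C@H](O[Si](C)(C)C(C)(C)C)C[C@H]12
F10 | step 13 | (3aR,5R,6Z,10Z,11aR)-5-hydroxy-10-(hydroxymethyl)-6-methyl-3-methylidene-3a,4,5,8,9,11a-hexahydrocyclodeca[b]furan-2(3H)-one | C=C1C(=O)O[C@@H]2/C=C(\CO)CC/C=C(/C)[C@H](O)C[C@H]12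
F11 | step 13 | [(3aR,5R,6Z,10Z,11aR)-5-hydroxy-6-methyl-3-methylidene-2-oxo-2,3,3a,4,5,8,9,11a-octahydrocyclodeca[b]furan-10-yl]methyl 3-methylbutanoate | C=C1C(=O)O[C@@H]2/C=C(\COC(=O)CC(C)C)CC/C=C(/C)[C@H](O)C[C@H]12
F12 | step 11 | (2Z,6Z,8S)-10-hydroxy-7-methyl-8-(TBS-oxy)-3-[(TBS-oxy)methyl]deca-2,6-dienal | O=C/C=C(\CO[Si](C)(C)C(C)(C)C)CC/C=C(/C)[C@H](CCO)O[Si](C)(C)C(C)(C)C
F13 | step 11 | (3S,4Z,8Z)-10,10-dimethoxy-4-methyl-3-(TBS-oxy)-8-[(TBS-oxy)methyl]deca-4,8-dien-1-ol | COC(OC)/C=C(\CO[Si](C)(C)C(C)(C)C)CC/C=C(/C)[C@H](CCO)O[Si](C)(C)C(C)(C)C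
F14 | step 11 | (3S,4Z,8Z)-10,10-dimethoxy-4-methyl-3-(TBS-oxy)-8-[(TBS-oxy)methyl]deca-4,8-dienal | COC(OC)/C=C(\CO[Si](C)(C)C(C)(C)C)CC/C=C(/C)[C@H](CC=O)O[Si](C)(C)C(C)(C)C
F15 | step 11 | methyl (5S,6Z,10Z)-3-hydroxy-12,12-dimethoxy-6-methyl-2-methylidene-5-(TBS-oxy)-10-[(TBS-oxy)methyl]dodeca-6,10-dienoate | COC(OC)/C=C(\CO[Si](C)(C)C(C)(C)C)CC/C=C(/C)[C@H](CC(O)C(=C)C(=O)OC)O[Si](C)(C)C(C)(C)C
F16 | step 11 | methyl (2Z,5S,6Z,10Z)-2-(bromomethyl)-12,12-dimethoxy-6-methyl-5-(TBS-oxy)-10-[(TBS-oxy)methyl]dodeca-2,6,10-trienoate | COC(OC)/C=C(\CO[Si](C)(C)C(C)(C)C)CC/C=C(/C)[C@H](C/C=C(\CBr)C(=O)OC)O[Si](C)(C)C(C)(C)C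
F17 | step 8 | methyl (2Z)-6-oxo-3-[(TBS-oxy)methyl]hex-2-enoate | COC(=O)/C=C(\CO[Si](C)(C)C(C)(C)C)CCC=O
F18 | step 8 | methyl (2Z,6Z)-7-iodo-3-[(TBS-oxy)methyl]octa-2,6-dienoate | COC(=O)/C=C(\CO[Si](C)(C)C(C)(C)C)CC/C=C(/C)I
F19 | step 8 | 3-hydroxypropyl 2,2-dimethylpropanoate | CC(C)(C)C(=O)OCCCO
F20 | step 8 | 3-oxopropyl 2,2-dimethylpropanoate | CC(C)(C)C(=O)OCCC=O
F21 | step 8 | methyl (2Z,6Z,8S)-8-hydroxy-7-methyl-10-(pivaloyloxy)-3-[(TBS-oxy)methyl]deca-2,6-dienoate | COC(=O)/C=C(\CO[Si](C)(C)C(C)(C)C)CC/C=C(/C)[C@@H](O)CCOC(=O)C(C)(C)C
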